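A direct plan would make ring C last by Friedel–Crafts acylation: the symmetric phenol A1 would displace tosylate from the enol tosylate A2, the ester would be saponified to the 3-aryloxyacrylic acid A3, and an acid anhydride would close C4–C4a to the tris-benzylated isoflavone A4. All benzyl-type ethers would then be removed (triol A5), O7 and O4′ re-benzylated, the chelated 5-OH methylated and the benzyl groups removed again.
Weak point 1, the end game (deprotect, re-protect, methylate, deprotect): four steps that would form no skeletal bond, forced by a symmetric ring A that hides the 5-OMe/7-OH difference until the end.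
Weak point 2, the Friedel–Crafts closure of A3: three benzylic ethers and an aryl enol ether would meet an acylium ion and strong acid late in the route, with debenzylation, C-benzylation and loss of the phenol as side paths.
Weak point 3, the run-up: two steps to the simple phenol A1 and six to A3, spent only to hang a C3 acid on a phenol oxygen through an enol tosylate that can isomerise or exchange.

**Retrosynthetic overview**
The target would come by hydrogenolysis from its 7,4′-bis(benzyl-type) ether, and this from a 2′-hydroxychalcone by a biomimetic oxidative 1,2-aryl shift; the chalcone would come from an aldol condensation of a ring A acetophenone with a ring B aldehyde.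
The key step breaks C2–C1′ and forms C3–C1′: ring B (4-oxygenated 3,5-dimethoxyphenyl, a good migrating group through a phenonium ion) moves to the carbon next to C4=O, as isoflavone synthase does on a flavanone, and ring C then closes at O1–C2 in the same flask.
Rings A and B are bought; ring C is formed last, from the rearranged C3 chain.
Ring A is 2,4-dihydroxy-3-methylacetophenone, whose chelated 2-OH (future 5-OMe) and free 4-OH (future 7-OH) differ from the start; O1 is added by ketone-directed C–H borylation–oxidation, so C5-OMe, C6-Me, C7-O and C8-H are fixed before the core exists.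
Hence no symmetric ring A and no end-game protecting-group exchange, no acylium chemistry on the protected molecule, and ring B enters in one step.

Key step: step 5

Remark: 2,4-dihydroxy-3-methylacetophenone and 4-(benzyloxy)-3,5-dimethoxybenzaldehyde are taken as catalogue compounds; the aldehyde would otherwise cost one Williamson step from syringaldehyde.

Step 1
Reactants: 1 2,4-dihydroxy-3-methylacetophenone; 2 4-methylbenzyl bromide
Product: 3 1-{2-hydroxy-3-methyl-4-[(4-methylbenzyl)oxy]phenyl}ethan-1-one
Conditions: 2 (1.05 equiv), K2CO3, acetone, reflux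
Reagents that add atoms: 4-methylbenzyl bromide (2), Cc1ccc(CBr)cc1
Why: Williamson etherification in which only the free, more acidic 4-OH should react, because the 2-OH is held in a hydrogen bond to the acetyl C=O; the 4-methylbenzyl group is taken because each of its arene C–H bonds lies ortho to a substituent (inert in step 3) and it leaves by hydrogenolysis.

Step 2
Reactants: 3 1-{2-hydroxy-3-methyl-4-[(4-methylbenzyl)oxy]phenyl}ethan-1-one
Product: 4 1-{2-methoxy-3-methyl-4-[(4-methylbenzyl)oxy]phenyl}ethan-1-one
Conditions: MeI (excess), K2CO3, DMF, 60 °C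
Reagents that add atoms: iodomethane, CI
Why: Williamson O-methylation of the chelated phenol under forcing conditions in a dipolar aprotic solvent, which fixes the future 5-OMe between the acyl carbon and the C-methyl group before any ring of the core is built.

Step 3
Reactants: 4 1-{2-methoxy-3-methyl-4-[(4-methylbenzyl)oxy]phenyl}ethan-1-one
Product: 6 1-{6-hydroxy-2-methoxy-3-methyl-4-[(4-methylbenzyl)oxy]phenyl}ethan-1-one, via pinacol arylboronate 5 (not isolated)
Conditions: [Ir(OMe)(cod)]2 (cat.), AsPh3 (cat.), B2pin2 (1.1 equiv), octane, 120 °C; then NaBO3·4H2O, THF–H2O, rt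
Reagents that add atoms: bis(pinacolato)diboron, CC1(C)OB(OC1(C)C)B1OC(C)(C)C(C)(C)O1 (atoms in 5 only); sodium perborate, [Na+].[O-]OB=O
Why: Ketone-directed iridium-catalysed ortho C–H borylation, in which the acetyl oxygen binds the iridium boryl complex that the monodentate arsine leaves unsaturated and should deliver boron to C6–H, the only C–H ortho to the ketone, followed by perborate oxidation of the arylboronate (1,2-aryl shift from boron to oxygen), which places the future O1.

Step 4
Reactants: 6 1-{6-hydroxy-2-methoxy-3-methyl-4-[(4-methylbenzyl)oxy]phenyl}ethan-1-one; 7 4-(benzyloxy)-3,5-dimethoxybenzaldehyde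
Product: 8 (E)-3-[4-(benzyloxy)-3,5-dimethoxyphenyl]-1-{6-hydroxy-2-methoxy-3-methyl-4-[(4-methylbenzyl)oxy]phenyl}prop-2-en-1-one
Conditions: KOH (50% aq., excess), EtOH, rt; then dil. HCl, 0 °C
Reagents that add atoms: 4-(benzyloxy)-3,5-dimethoxybenzaldehyde (7), COc1cc(C=O)cc(OC)c1OCc1ccccc1
Why: Claisen–Schmidt condensation (aldol addition of the ketone enolate to the non-enolisable aldehyde, then E1cB loss of water), which should give the conjugated E enone under thermodynamic control and keep it as the open chalcone through the hydrogen bond of the 6-OH to the carbonyl.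

Step 5
Reactants: 8 (E)-3-[4-(benzyloxy)-3,5-dimethoxyphenyl]-1-{6-hydroxy-2-methoxy-3-methyl-4-[(4-methylbenzyl)oxy]phenyl}prop-2-en-1-one
Product: 10 3-[4-(benzyloxy)-3,5-dimethoxyphenyl]-5-methoxy-6-methyl-7-[(4-methylbenzyl)oxy]-4H-chromen-4-one, via dimethyl acetal 9 (not isolated)
Conditions: Tl(NO3)3·3H2O (1.1 equiv), MeOH–HC(OMe)3, rt; then 10% aq. HCl, 50 °C
Reagents that add atoms: methanol, CO (atoms in 9 only)
Why: Trivalent thallium adds to the enone C=C together with methanol (oxythallation: MeO at the benzylic carbon that bears ring B, Tl at the carbon next to C=O), ring B then shifts to that carbon through a phenonium ion as monovalent thallium departs, and the methoxy-stabilised cation left behind is trapped by methanol as acetal 9; this forms C3–C1′ and turns the 1,3-diaryl chain into the 1,2-diaryl chain of an isoflavone. The closest known reaction type is the Tl(NO3)3-mediated oxidative rearrangement of 2′-hydroxychalcones that carry a 4-alkoxy ring B to isoflavones, the laboratory counterpart of the enzymatic flavanone-to-isoflavone aryl shift. Acid then ionises the acetal, the chelated phenol oxygen (future O1) attacks the oxocarbenium carbon (future C2) in a 6-exo-trig closure of ring C (O1, C2, C3, C4, C4a, C8a), and loss of the second methanol gives the C2=C3 bond. No stereocentre remains, since the one at C3 of 9 is racemic and is erased on elimination. The step needs the aryl shift to win over aurone formation and over oxidation of the arenes; the 4-benzyloxy oxygen para to C1′ stabilises both the benzylic cation and the phenonium ion, the phenol is deactivated by its hydrogen bond to the carbonyl, and all other phenols are capped. The substitution pattern of ring A cannot drift, because the 6-OH is the only free phenol of 9.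

Step 6
Reactants: 10 3-[4-(benzyloxy)-3,5-dimethoxyphenyl]-5-methoxy-6-methyl-7-[(4-methylbenzyl)oxy]-4H-chromen-4-one
Product: 11 7-hydroxy-3-(4-hydroxy-3,5-dimethoxyphenyl)-5-methoxy-6-methyl-4H-chromen-4-one
Conditions: H2 (1 atm), 10% Pd/C, THF–MeOH, rt
Reagents that add atoms: none
Why: Hydrogenolysis of the two benzylic C–O bonds over palladium, which should be faster than reduction of the C2=C3 bond of the chromone and should leave the three aryl methyl ethers untouched.

**Compound list**
1 | 1-(2,4-dihydroxy-3-methylphenyl)ethan-1-one (2,4-dihydroxy-3-methylacetophenone) | CC(=O)c1ccc(O)c(C)c1O | starting material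
2 | 4-methylbenzyl bromide | Cc1ccc(CBr)cc1 | starting material
3 | 1-{2-hydroxy-3-methyl-4-[(4-methylbenzyl)oxy]phenyl}ethan-1-one | CC(=O)c1ccc(OCc2ccc(C)cc2)c(C)c1O | intermediate
4 | 1-{2-methoxy-3-methyl-4-[(4-methylbenzyl)oxy]phenyl}ethan-1-one | CC(=O)c1ccc(OCc2ccc(C)cc2)c(C)c1OC | intermediate
5 | 1-{2-methoxy-3-methyl-4-[(4-methylbenzyl)oxy]-6-(4,4,5,5-tetramethyl-1,3,2-dioxaborolan-2-yl)phenyl}ethan-1-one | CC(=O)c1c(B2OC(C)(C)C(C)(C)O2)cc(OCc2ccc(C)cc2)c(C)c1OC | intermediate (not isolated)
6 | 1-{6-hydroxy-2-methoxy-3-methyl-4-[(4-methylbenzyl)oxy]phenyl}ethan-1-one | CC(=O)c1c(O)cc(OCc2ccc(C)cc2)c(C)c1OC | intermediate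
7 | 4-(benzyloxy)-3,5-dimethoxybenzaldehyde | COc1cc(C=O)cc(OC)c1OCc1ccccc1 | starting material
8 | (E)-3-[4-(benzyloxy)-3,5-dimethoxyphenyl]-1-{6-hydroxy-2-methoxy-3-methyl-4-[(4-methylbenzyl)oxy]phenyl}prop-2-en-1-one | COc1cc(/C=C/C(=O)c2c(O)cc(OCc3ccc(C)cc3)c(C)c2OC)cc(OC)c1OCc1ccccc1 | intermediate (key-step precursor)
9 | 2-[4-(benzyloxy)-3,5-dimethoxyphenyl]-1-{6-hydroxy-2-methoxy-3-methyl-4-[(4-methylbenzyl)oxy]phenyl}-3,3-dimethoxypropan-1-one (racemic) | COC(OC)C(C(=O)c1c(O)cc(OCc2ccc(C)cc2)c(C)c1OC)c1cc(OC)c(OCc2ccccc2)c(OC)c1 | intermediate (not isolated)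
10 | 3-[4-(benzyloxy)-3,5-dimethoxyphenyl]-5-methoxy-6-methyl-7-[(4-methylbenzyl)oxy]-4H-chromen-4-one | COc1cc(-c2coc3cc(OCc4ccc(C)cc4)c(C)c(OC)c3c2=O)cc(OC)c1OCc1ccccc1 | intermediate (key-step product)
11 | 7-hydroxy-3-(4-hydroxy-3,5-dimethoxyphenyl)-5-methoxy-6-methyl-4H-chromen-4-one | COc1cc(-c2coc3cc(O)c(C)c(OC)c3c2=O)cc(OC)c1O | target

Total step count: 6. Longest linear sequence: 6 steps (1 → 3 → 4 → 6 → 8 → 10 → 11).

**Steps most likely to fail**

Step 5 (key step). The aryl shift may lose to attack of the free phenol on the thallium-activated alkene (the aurone pathway), or the electron-rich arenes may be oxidised before migration. The fallback sets out from 6 and builds ring C first, then attaches ring B by cross-coupling. Condensation of 6 with N,N-dimethylformamide dimethyl acetal should give (E)-3-(dimethylamino)-1-{6-hydroxy-2-methoxy-3-methyl-4-[(4-methylbenzyl)oxy]phenyl}prop-2-en-1-one F1. Iodine in chloroform should close it to 3-iodo-5-methoxy-6-methyl-7-[(4-methylbenzyl)oxy]-4H-chromen-4-one F2. The coupling partner would come from 4-bromo-2,6-dimethoxyphenol: benzylation (BnBr, K2CO3) to 2-(benzyloxy)-5-bromo-1,3-dimethoxybenzene F3, then n-BuLi, B(OiPr)3 and aqueous acid to [4-(benzyloxy)-3,5-dimethoxyphenyl]boronic acid F4. Suzuki–Miyaura coupling of F2 with F4 (Pd(PPh3)4, Na2CO3, DME–H2O, 80 °C) comes back to the route at 10.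

Step 3. The crowded, twisted acetyl group may deliver iridium poorly (low conversion), boron may enter at C5–H without direction, or the pinacolborane formed may reduce the ketone. The fallback sets out from 4 and moves the oxygen in through an aryne instead of a C–H borylation.
- Baeyer–Villiger oxidation (3-chloroperbenzoic acid, CH2Cl2) should give 2-methoxy-3-methyl-4-[(4-methylbenzyl)oxy]phenyl acetate F5, and K2CO3 in MeOH the phenol 2-methoxy-3-methyl-4-[(4-methylbenzyl)oxy]phenol F6.
- Isopropyl isocyanate would give 2-methoxy-3-methyl-4-[(4-methylbenzyl)oxy]phenyl N-isopropylcarbamate F7.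
- Carbamate-directed ortho-lithiation at the only free ortho position (N-silylation in situ, n-BuLi, TMEDA, −78 °C, then Me3SiCl) would give 2-methoxy-3-methyl-4-[(4-methylbenzyl)oxy]-6-(trimethylsilyl)phenyl N-isopropylcarbamate F8.
- Cleavage of the carbamate with DBU and Et2NH and trapping of the phenoxide with PhNTf2 would give 2-methoxy-3-methyl-4-[(4-methylbenzyl)oxy]-6-(trimethylsilyl)phenyl trifluoromethanesulfonate F9.
- CsF in THF with acetic acid should generate 3-methoxy-4-methyl-5-[(4-methylbenzyl)oxy]benzyne F10, which inserts into the C–O bond of the acid. The acetate oxygen adds to the aryne carbon remote from the methoxy group and the aryl anion next to the methoxy group takes the acetyl group, which comes back to the route at 6 with the regiochemistry fixed by the aryne.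

Step 6. The C2=C3 bond may be reduced along with the benzylic ethers (isoflavanone formation), or cleavage of the 7-O ether may stall. The fallback sets out from 10 and replaces hydrogenolysis by acidolysis: trifluoroacetic acid with pentamethylbenzene as cation scavenger at rt should remove both benzyl-type groups by an SN1 path and leave the methyl ethers and the chromone intact, ending at 11 with no new intermediate.

**Further compounds**
F1 | step 5 | (E)-3-(dimethylamino)-1-{6-hydroxy-2-methoxy-3-methyl-4-[(4-methylbenzyl)oxy]phenyl}prop-2-en-1-one | CN(C)/C=C/C(=O)c1c(O)cc(OCc2ccc(C)cc2)c(C)c1OC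
F2 | step 5 | 3-iodo-5-methoxy-6-methyl-7-[(4-methylbenzyl)oxy]-4H-chromen-4-one | COc1c(C)c(OCc2ccc(C)cc2)cc2occ(I)c(=O)c12
F3 | step 5 | 2-(benzyloxy)-5-bromo-1,3-dimethoxybenzene | COc1cc(Br)cc(OC)c1OCc1ccccc1
F4 | step 5 | [4-(benzyloxy)-3,5-dimethoxyphenyl]boronic acid | COc1cc(B(O)O)cc(OC)c1OCc1ccccc1
F5 | step 3 | 2-methoxy-3-methyl-4-[(4-methylbenzyl)oxy]phenyl acetate | CC(=O)Oc1ccc(OCc2ccc(C)cc2)c(C)c1OC
F6 | step 3 | 2-methoxy-3-methyl-4-[(4-methylbenzyl)oxy]phenol | COc1c(O)ccc(OCc2ccc(C)cc2)c1C
F7 | step 3 | 2-methoxy-3-methyl-4-[(4-methylbenzyl)oxy]phenyl N-isopropylcarbamate | CC(C)NC(=O)Oc1ccc(OCc2ccc(C)cc2)c(C)c1OC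
F8 | step 3 | 2-methoxy-3-methyl-4-[(4-methylbenzyl)oxy]-6-(trimethylsilyl)phenyl N-isopropylcarbamate | CC(C)NC(=O)Oc1c([Si](C)(C)C)cc(OCc2ccc(C)cc2)c(C)c1OC
F9 | step 3 | 2-methoxy-3-methyl-4-[(4-methylbenzyl)oxy]-6-(trimethylsilyl)phenyl trifluoromethanesulfonate | COc1c(OS(=O)(=O)C(F)(F)F)c([Si](C)(C)C)cc(OCc2ccc(C)cc2)c1C
F10 | step 3 | 3-methoxy-4-methyl-5-[(4-methylbenzyl)oxy]benzyne | COC1=C(C)C(OCc2ccc(C)cc2)=CC#C1
F0 | step 6 | none | none
A1 | direct plan | 4-methyl-3,5-bis[(4-methylbenzyl)oxy]phenol | Cc1ccc(COc2cc(O)cc(OCc3ccc(C)cc3)c2C)cc1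
A2 | direct plan | methyl (Z)-2-[4-(benzyloxy)-3,5-dimethoxyphenyl]-3-{[(4-methylphenyl)sulfonyl]oxy}prop-2-enoate | COC(=O)/C(=C\OS(=O)(=O)c1ccc(C)cc1)c1cc(OC)c(OCc2ccccc2)c(OC)c1
A3 | direct plan | (Z)-3-{3,5-bis[(4-methylbenzyl)oxy]-4-methylphenoxy}-2-[4-(benzyloxy)-3,5-dimethoxyphenyl]prop-2-enoic acid | OC(=O)/C(=C\Oc1cc(OCc2ccc(C)cc2)c(C)c(OCc2ccc(C)cc2)c1)c1cc(OC)c(OCc2ccccc2)c(OC)c1
A4 | direct plan | 3-[4-(benzyloxy)-3,5-dimethoxyphenyl]-6-methyl-5,7-bis[(4-methylbenzyl)oxy]-4H-chromen-4-one | COc1cc(-c2coc3cc(OCc4ccc(C)cc4)c(C)c(OCc4ccc(C)cc4)c3c2=O)cc(OC)c1OCc1ccccc1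
A5 | direct plan | 5,7-dihydroxy-3-(4-hydroxy-3,5-dimethoxyphenyl)-6-methyl-4H-chromen-4-one | COc1cc(-c2coc3cc(O)c(C)c(O)c3c2=O)cc(OC)c1O
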